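(The data were generated by integration with constants of no real substance; scatter was added.)

Time moved nothing I could read in the zeta flask: complex with three exchanged stood at 17.1% after 1.50 h and at 17.2% after 20.0 h, with a scatter of 1 percentage point.

| setting | zeta | delta | epsilon | alpha | summer | dawn |
|---|---|---|---|---|---|---|
| starting complex | 0.063 M | 0.065 M | 0.11 M | 0.050 M | 0.050 M | 0.10 M |
| incoming ligand | 0.10 M | 0.10 M | 0.10 M | 0.077 M | 0.100 M | 0.0600 M |
| temperature | 20 °C | 45 °C | 20 °C | 45 °C | 25 °C | 65 °C |
| remark | run made earlier | run made earlier | run made earlier | run made earlier |  |  |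
| time |  |  |  |  | 25 h | 25 h |

- zeta (time / h: complex with three exchanged / %, starting complex / %): 1.50: 17.1, 30.3; 4.00: 16.2, 29.1; 8.00: 17.8, 30.1; 12.0: 17.6, 29.4; 20.0: 17.2, 28.6
- delta (time / h: complex with three exchanged / %, starting complex / %): 0.500: 13.1, 34.7; 1.33: 13.8, 35.3; 3.00: 11.0, 35.6; 4.00: 14.4, 37.0; 8.00: 14.3, 34.7
- epsilon (time / h: complex with three exchanged / %, starting complex / %): 4.00: 5.0, 54.2; 8.00: 5.2, 55.6; 10.0: 4.1, 53.7; 15.0: 2.8, 53.9; 20.0: 5.2, 53.0
- alpha (time / h: complex with three exchanged / %, starting complex / %): 1.33: 12.8, 34.7; 3.00: 13.4, 36.7; 4.00: 15.1, 36.5; 6.00: 14.7, 36.0; 8.00: 12.1, 35.1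

(each reading ± 1 percentage point)

- which of the two ends with the higher amount of complex with three exchanged, in percent of the starting complex charged ("neither" if they lie within 2 percentage points) (summer / dawn / neither)
- complex with three exchanged at the end, in percent of the starting complex charged, summer
- complex with three exchanged at the end, in percent of the starting complex charged, dawn



But zeta stood still with 28.6% of starting complex present, so I suspected the incoming ligand of being the limiting reagent and wrote its balance. I assumed each exchange spends one incoming ligand, so I carried the ligand budget: [incoming ligand] charged over [starting complex] charged, 2.00 in summer.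

Zeta's budget is 1.59. If its unread remainder were complex with two exchanged, its last readings would have spent 1.60, near that budget. Delta and alpha have different charges but budgets of 1.54 and 1.54, and their last readings of starting complex were 34.7% and 35.1%.

Epsilon's budget is 0.909, so between epsilon and zeta a unit of budget bought 18 points. My line, drawn from those two last readings at 20 °C, gave summer 24.5%. It reached zero near a budget of 0.615, and dawn's 0.600 lies below that, so, taking the line to hold at 65 °C as well, I put dawn near zero.

The forecast said summer, with 23% for summer and 2.5% for dawn, where “there is too little ligand to reach the third exchange”.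

The flasks gave 29.3% in summer and 1.37% in dawn, so summer ended higher.

    complex with two exchanged + incoming ligand → leaving ligand + complex with three exchanged (k = 0.00880 M⁻¹ s⁻¹, Ea = 58.0 kJ mol⁻¹)
    starting complex + incoming ligand → leaving ligand + complex with one exchanged (k = 0.0180 M⁻¹ s⁻¹, Ea = 56.0 kJ mol⁻¹)
    incoming ligand → decomposed reagent (k = 5.10 × 10⁻⁵ s⁻¹, Ea = 104 kJ mol⁻¹)
    complex with one exchanged + incoming ligand → leaving ligand + complex with two exchanged (k = 0.140 M⁻¹ s⁻¹, Ea = 52.0 kJ mol⁻¹)
    (constants at 25 °C)

Summer stopped because its budget was spent: incoming ligand stood at 0% of its charge after 25.0 h, and holding it at its charge gives 100% of complex with three exchanged instead of 29.3%. Of the budget of 2.00, decomposed reagent took 0.0967, leaving 1.90 for exchanges.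

The neighbour of summer charged with 0.20 M of starting complex has a budget of 0.500, below the zero of my line, so the line puts it near zero. That flask gave 1.26% of complex with three exchanged.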